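## The problem

The target, 3-(4-hydroxyphenyl)-5-methoxy-4,7-diphenylbenzofuran-2,6-dione (20), is a fully substituted quinone methide. A six-membered carbocycle (ring A: C3a, C4, C5, C6, C7, C7a) is fused along C3a–C7a to an unsaturated five-membered lactone (ring B: O1, C2, C3). Ring A carries no hydrogen: it bears two phenyl groups (C4, C7), three oxygens in three different states (O1 acylated, O5 methylated, O6 as carbonyl) and the exocyclic C3=C3a bond. The central task is therefore regiochemical, and the three oxygens must be distinguished from the moment they are introduced, because late selective alkylation of such a polyphenol cannot be relied on.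

The molecule has no stereocentre. The only stereogenic carbon on the route (C3 as a carbinol) is formed racemic and becomes trigonal in the last step, so there is no stereochemical relay to plan.

The functionality is fragile. C3 of the quinone methide is electrophilic, the C5 methoxy group sits on an alpha-alkoxy enone that strong Lewis acids can strip, the lactone is an enol ester open to solvolysis, and the free 4'-phenol and the electron-rich core are easily over-oxidised. The chromophore should therefore appear last and preferably without an oxidant.

The feature that makes the key step possible is the triad C3a–C3(aryl)–C2(=O) with O1 on the neighbouring C7a. This is the pattern an anionic 1,2-aryl shift produces when a C7a phenoxide adds to the outer carbonyl of a benzil attached at C3a. The tertiary hydroxyl left on C3 is para-related through ring A to O6, so loss of water alone gives the C3=C3a/C6=O quinone methide at the correct oxidation level.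

## Retrosynthesis

**20 back to 18 (through 19).** No skeletal bond is cut. The C3=C3a and C6=O double bonds are traced back to a C3 hydroxyl and a C6 hydroxyl (formal addition of water across C3 and O6), which gives triol 19. With O6 and O4' masked as isopropyl and benzyl ethers this becomes carbinol 18. The neighbouring option, a 3-H lactone oxidised at the end, would place an oxidant on an electron-rich polyphenol, whereas the carbinol already holds the oxidation level. Keeping O6 as an ether until the end also prevents the C3 oxygen from leaving prematurely. Precursor 18 is an ordinary protected lactone without the reactive chromophore. The forward step must cleave a secondary alkyl ether and a benzyl ether, spare the C5 methyl ether and the lactone, and lose water without a redox change.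

**18 back to 15 (through 17 and 16).** The O1–C2 and C3–aryl bonds are cut, a retro-1,2-aryl shift with opening of ring B. This leads through hemiketal 17 and the free ortho-hydroxybenzil 16 to its acetate 15. Cutting C2–C3 instead would need an acyl anion equivalent or carbon monoxide at a hindered benzylic centre. Cutting C3–C3a would need an intermolecular Friedel–Crafts attack at the most crowded ring position. The chosen cut turns the quaternary carbinol into a plain diaryl diketone and lets the ring oxygen deliver itself. Ring B and the quaternary carbon disappear, and 15 is an acyclic benzil on a finished ring A. The forward reaction requires the phenoxide to add to the outer carbonyl and the aryl group on that carbon to migrate to the inner one.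

**15 back to 12 and 13 (through 14).** The two carbonyl oxygens are removed to give diarylalkyne 14, and the arene–alkyne bond (the future C3a–C3 bond) is then cut to give aryl iodide 12 and the purchasable alkyne 13. An alkyne is linear and small, enters under neutral conditions and brings C3, C2 and the 4'-oxygenated ring in one piece. Direct acylation of the crowded ring position with an aroylformyl unit has none of these advantages. The forward steps require a cross-coupling at an iodide flanked by an acetoxy and a phenyl group, and an alkyne dioxygenation that spares the ethers and the acetate.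

**12 back to 10 (through 11).** The acetyl group and the carbon–iodine bond are removed. Phenol 10 has a single ring hydrogen, at the future C3a and ortho to the hydroxyl, so the halogenation to 11 has no regiochemical choice. The acetate keeps the ortho-alkynylphenol from closing to a benzofuran, and it is the group that the key step later removes.

**10 back to 7 (through 9 and 8).** The C3a–C7a bond of ring A is cut: retro-enolisation to cyclohexadienone 9, retro-6π electrocyclisation to dienylketene 8, and ring closure to cyclobutenone 7. Stepwise substitution of a simpler arene would have to differentiate three oxygens and set two phenyl groups para to each other. The cyclobutenone route reads the whole pattern from the order in which nucleophiles are added to a squarate: free hydroxyl at the future O1, isopropyl at O6, methyl at O5. Precursor 7 is a four-membered ring carrying every substituent. The forward reaction requires the methoxy group to rotate outward on ring opening so that the styryl unit faces the ketene.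

**7 back to 3, 4 and 1 (through 6, 5 and 2).** The bond between the carbinol carbon of 7 and the vinyl group (the future C4–C5 bond) and the O–methyl bond are cut. This gives dione 3 and bromide 4, which reacts as vinyllithium 5 through alkoxide 6. Cutting the remaining phenyl–ring bond (future C7–phenyl) leads through adduct 2 to diisopropyl squarate 1. The four squarate carbons become C7a, C7, C6 and C5; bromide 4 supplies C4, C3a and the C4 phenyl group. The second nucleophile must add to the carbonyl next to the isopropoxy-bearing carbon. This is secured because the other carbonyl of 3 is part of a vinylogous ester.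

## Roads not taken

Alternative 1: The strategic cut is C3a–C7a, ring A itself.
- **Forward key step:** heating the 4-methoxy-4-(1-phenylvinyl)cyclobutenone A1 (the same compound as 7) opens the four-membered ring to a dienylketene. A 6π electrocyclisation and enolisation then give phenol A2 (identical with 10), with O1 free, O5 methylated and O6 isopropylated.
- **Merits:** a squarate and two organolithium additions fix the whole substitution pattern of ring A, including the distinction among three oxygens, by construction and on well-precedented ground.
- **Weak points:** as a governing idea it stops at A2. C2, C3 and the hydroxyaryl ring are missing, the single free ring position must still become a quaternary oxygenated carbon, and the quinone-methide oxidation level is not addressed.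
- **Comparison:** for ring A this road is identical to the chosen plan, which uses it unchanged as step 3. The ring expansion is also the better-precedented of the two transformations. The chosen plan adds an answer for the harder half: one anionic cascade that makes ring B, the C3 quaternary centre and the final oxidation level.

Alternative 2: The cut is O1–C7a, made late and oxidatively.
- **Forward key step:** the catechol diarylacetic acid A3 is oxidised with Ag2O to ortho-quinone A4. The carboxylate adds in conjugate fashion to C7a and closes ring B, and further oxidation in the same flask gives the quinone methide xylerythrin A5.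
- **Merits:** the sequence is plausibly biomimetic, needs no protecting groups at the end, and produces ring B and the chromophore in one pot. Its endgame is shorter than the chosen one and uses no Lewis acid.
- **Weak points:** it ends at A5, the 5-hydroxy compound, whereas 20 is the 5-methyl ether. A5 has two acidic hydroxyls (the enolic 5-OH and the 4'-OH, which is vinylogously conjugated to the C6 carbonyl), so clean mono-methylation at O5 is not assured. The methyl group cannot be carried through, because a 5-O-methylated precursor is no longer a catechol and cannot give the ortho-quinone. A3 still needs the same pentasubstituted ring plus a diarylacetic acid side chain, so the front end is no shorter. The four-electron oxidation of an electron-rich polyphenol invites over-oxidation and decarboxylation.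
- **Comparison:** for xylerythrin itself this would be the better road. For its methyl ether the chosen plan offers a methyl group fixed on O5 from step 2 and a redox-neutral final step, against the shorter endgame of this alternative.

Alternative 3: The cut removes C2 as carbon monoxide, disconnecting C2–C3 and C2–O1.
- **Forward key step:** the ortho-hydroxybenzhydrol A6 would come in one step from phenol A2 and 4-isopropoxybenzaldehyde A7 by ortho-hydroxyalkylation. Carbonylation with Pd(OAc)2, 1,4-bis(diphenylphosphino)butane and an acid cocatalyst would ionise the benzylic alcohol, insert CO into the benzyl–palladium bond and trap the acyl group with the phenol, giving the racemic 3-H lactone A8.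
- **Merits:** it is convergent and the shortest of the routes: about four steps from A2 (hydroxyalkylation, carbonylation, dealkylation, oxidation) against six from 10 in the chosen plan. It avoids both the hindered cross-coupling and the alkyne oxidation.
- **Weak points:** the precedent for this carbonylative lactonisation is on simple ortho-hydroxybenzyl alcohols. Here the benzylic carbon is diaryl-substituted, flanked by the C4 phenyl group and next to a free electron-rich phenol, so ionisation can lead to an ortho-quinone methide and its oligomers instead of palladium capture. A8 lacks the C3 oxygen, so after dealkylation a separate two-electron oxidation of an electron-rich hydroxyaryl lactone is still required.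
- **Comparison:** this alternative is shorter by about two steps and would be preferable if the carbonylation held on this substrate. The chosen plan offers in return ring B bonds formed intramolecularly by anionic chemistry with a close known counterpart, no pressurised gas at a crowded centre, and an oxidation level that is built in.

Key step: step 8

Remark on the chemistry: the target has no stereocentre. Benzofuran numbering is used throughout (O1, C2, C3, C3a, C4 to C7, C7a, and 4' for the para position of the C3 aryl ring). Compounds 16 and 17 exist in the flask as potassium salts and are listed in neutral form. Phenyllithium, tert-butyllithium, methyl triflate and compound 13 are taken as purchasable.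

## Route

Step 1
Reactants: 1 diisopropyl squarate
Product: 3 3-isopropoxy-4-phenylcyclobut-3-ene-1,2-dione, via phenyllithium adduct 2 (not isolated)
Conditions: PhLi, THF, −78 °C; aq. NH4Cl; then 12 M HCl, CH2Cl2, rt
Reagents that add atoms: phenyllithium, [Li]c1ccccc1; water, O
Why: 1,2-Addition of the aryllithium to one squarate carbonyl gives carbinol 2; aqueous acid ionises the tertiary alcohol, water adds to the alkoxy-stabilised cation and one isopropanol is lost, the standard conversion of a dialkyl squarate into a 3-alkoxy-4-arylcyclobutenedione.

Step 2
Reactants: 3 3-isopropoxy-4-phenylcyclobut-3-ene-1,2-dione; 4 alpha-bromostyrene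
Product: 7 3-isopropoxy-4-methoxy-2-phenyl-4-(1-phenylvinyl)cyclobut-2-en-1-one (racemic), via (1-phenylvinyl)lithium 5 (not isolated), via lithium alkoxide adduct 6 (not isolated)
Conditions: 4, t-BuLi (2 equiv), THF, −78 °C; add 3, −78 °C; then MeOTf, −78 to 0 °C
Reagents that add atoms: methyl trifluoromethanesulfonate, COS(=O)(=O)C(F)(F)F
Why: Bromine–lithium exchange gives vinyllithium 5, which adds to the carbonyl next to the isopropoxy-bearing carbon because the other carbonyl is deactivated as a vinylogous ester; O-methylation of alkoxide 6 in the same flask sets the future C5 methyl ether. The quaternary carbon is formed racemic and ceases to be a stereocentre in step 3.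

Step 3
Reactants: 7 3-isopropoxy-4-methoxy-2-phenyl-4-(1-phenylvinyl)cyclobut-2-en-1-one
Product: 10 3-isopropoxy-4-methoxy-2,5-diphenylphenol, via dienylketene 8 (not isolated), via cyclohexadienone 9 (not isolated)
Conditions: PhMe, 110 °C
Reagents that add atoms: none
Why: Moore-type cyclobutenone ring expansion: conrotatory 4π ring opening with the methoxy group rotating outward gives dienylketene 8 with the styryl unit cis to the ketene, 6π electrocyclisation forms the future C3a–C7a bond, and enolisation of 9 gives the phenol with the methoxy group para to the new hydroxyl by construction.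

Step 4
Reactants: 10 3-isopropoxy-4-methoxy-2,5-diphenylphenol
Product: 11 2-iodo-5-isopropoxy-4-methoxy-3,6-diphenylphenol
Conditions: NIS, TsOH·H2O (cat.), MeCN, 0 °C to rt
Reagents that add atoms: N-iodosuccinimide, O=C1CCC(=O)N1I
Why: Electrophilic aromatic iodination at the only free ring position, which is ortho to the hydroxyl and para to the isopropoxy group; NIS is mild enough to spare the hydroquinone monoether.

Step 5
Reactants: 11 2-iodo-5-isopropoxy-4-methoxy-3,6-diphenylphenol
Product: 12 2-iodo-5-isopropoxy-4-methoxy-3,6-diphenylphenyl acetate
Conditions: Ac2O, pyridine, DMAP (cat.), CH2Cl2, rt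
Reagents that add atoms: acetic anhydride, CC(=O)OC(C)=O
Why: DMAP-catalysed O-acetylation of a hindered phenol; the acetate keeps the alkyne introduced next from cyclising onto the phenol and is the group the key step removes.

Step 6
Reactants: 12 2-iodo-5-isopropoxy-4-methoxy-3,6-diphenylphenyl acetate; 13 1-(benzyloxy)-4-ethynylbenzene
Product: 14 2-{[4-(benzyloxy)phenyl]ethynyl}-5-isopropoxy-4-methoxy-3,6-diphenylphenyl acetate
Conditions: PdCl2(PPh3)2 (cat.), CuI (cat.), Et3N, DMF, 60 °C
Reagents that add atoms: none
Why: Sonogashira coupling of an aryl iodide with a terminal arylacetylene; a tertiary amine is used as base so that the aryl acetate is not aminolysed and the phenol stays masked.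

Step 7
Reactants: 14 2-{[4-(benzyloxy)phenyl]ethynyl}-5-isopropoxy-4-methoxy-3,6-diphenylphenyl acetate
Product: 15 2-{2-[4-(benzyloxy)phenyl]-2-oxoacetyl}-5-isopropoxy-4-methoxy-3,6-diphenylphenyl acetate
Conditions: PdCl2 (cat.), DMSO, 140 °C
Reagents that add atoms: dimethyl sulfoxide, CS(C)=O
Why: Wacker-type dioxygenation of a diarylalkyne to a benzil, with DMSO as the stoichiometric oxidant and oxygen source; the ethers, the acetate and the arenes are inert to this neutral oxidant.

Step 8
Reactants: 15 2-{2-[4-(benzyloxy)phenyl]-2-oxoacetyl}-5-isopropoxy-4-methoxy-3,6-diphenylphenyl acetate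
Product: 18 3-[4-(benzyloxy)phenyl]-3-hydroxy-6-isopropoxy-5-methoxy-4,7-diphenylbenzofuran-2(3H)-one (racemic), via free ortho-hydroxybenzil 16 (not isolated), via 2-aryl-2-hydroxybenzofuran-3-one hemiketal 17 (not isolated)
Conditions: K2CO3, MeOH–THF, rt to 50 °C; then 1 M HCl
Reagents that add atoms: none
Why: Methoxide formed from K2CO3 in methanol transesterifies the aryl acetate and releases the phenoxide of 16. This oxygen adds to the outer carbonyl in a 5-exo-trig closure (O1–C2) to give the hemiketal alkoxide of 17; the inner carbonyl is out of reach because attack there would need a four-membered ring. The alkoxide on C2 then reforms a carbonyl while the 4-(benzyloxy)phenyl group migrates with its bonding pair to the adjacent ketone carbon (C3–aryl), a benzilic ester rearrangement with an internal aryloxide as nucleophile; the closest known reaction is the base-induced isomerisation of 2-aryl-2-hydroxybenzofuran-3(2H)-ones to 3-aryl-3-hydroxybenzofuran-2(3H)-ones. The exchange of a ketone for a lactone carbonyl drives the shift, and the ring fixes its direction, since only the aryl group on C2 can move to C3. Should external methoxide add first, either aryl shift would give the same diarylglycolate, which lactonises onto the free phenol, so both manifolds converge on 18, and the acidic work-up recloses any lactone opened by methanol. C3 becomes a stereocentre with no controlling element and is formed racemic, which is immaterial because step 9 makes it trigonal. The only chemoselectivity needed is that the benzyl, isopropyl and methyl ethers stay inert to carbonate, and O6 is kept as an ether so that the new C3 oxygen cannot be expelled under base.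

Step 9
Reactants: 18 3-[4-(benzyloxy)phenyl]-3-hydroxy-6-isopropoxy-5-methoxy-4,7-diphenylbenzofuran-2(3H)-one
Product: 20 3-(4-hydroxyphenyl)-5-methoxy-4,7-diphenylbenzofuran-2,6-dione, via triol 19 (not isolated)
Conditions: BCl3, C6HMe5, CH2Cl2, −78 to 0 °C; then 1 M HCl, THF, rt
Reagents that add atoms: none
Why: BCl3 cleaves the isopropyl aryl ether selectively beside the neighbouring methyl ether and, with pentamethylbenzene as benzyl-cation trap, the benzyl ether (Lewis-acid ether cleavage). Triol 19 is a tertiary benzylic alcohol para-related to the free O6 hydroxyl, and under the acidic quench it loses water by 1,6-elimination to the fully conjugated quinone methide, so no oxidant is needed and the racemic C3 centre disappears.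

## Compound list

1 | diisopropyl squarate (3,4-diisopropoxycyclobut-3-ene-1,2-dione) | CC(C)OC1=C(OC(C)C)C(=O)C1=O | starting material
2 | 4-hydroxy-2,3-diisopropoxy-4-phenylcyclobut-2-en-1-one (racemic) | CC(C)OC1=C(OC(C)C)C(O)(c2ccccc2)C1=O | intermediate (not isolated)
3 | 3-isopropoxy-4-phenylcyclobut-3-ene-1,2-dione | CC(C)OC1=C(c2ccccc2)C(=O)C1=O | intermediate
4 | alpha-bromostyrene ((1-bromovinyl)benzene) | BrC(=C)c1ccccc1 | starting material
5 | (1-phenylvinyl)lithium | [Li]C(=C)c1ccccc1 | intermediate (not isolated)
6 | lithium 2-isopropoxy-4-oxo-3-phenyl-1-(1-phenylvinyl)cyclobut-2-en-1-olate (racemic) | CC(C)OC1=C(c2ccccc2)C(=O)C1([O-])C(=C)c1ccccc1.[Li+] | intermediate (not isolated)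
7 | 3-isopropoxy-4-methoxy-2-phenyl-4-(1-phenylvinyl)cyclobut-2-en-1-one (racemic) | CC(C)OC1=C(c2ccccc2)C(=O)C1(OC)C(=C)c1ccccc1 | intermediate
8 | (3Z)-3-isopropoxy-4-methoxy-2,5-diphenylhexa-1,3,5-trien-1-one | O=C=C(c1ccccc1)/C(OC(C)C)=C(OC)\C(=C)c1ccccc1 | intermediate (not isolated)
9 | 3-isopropoxy-4-methoxy-2,5-diphenylcyclohexa-2,4-dien-1-one | O=C1CC(c2ccccc2)=C(OC)C(OC(C)C)=C1c1ccccc1 | intermediate (not isolated)
10 | 3-isopropoxy-4-methoxy-2,5-diphenylphenol | COc1c(OC(C)C)c(-c2ccccc2)c(O)cc1-c1ccccc1 | intermediate
11 | 2-iodo-5-isopropoxy-4-methoxy-3,6-diphenylphenol | COc1c(OC(C)C)c(-c2ccccc2)c(O)c(I)c1-c1ccccc1 | intermediate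
12 | 2-iodo-5-isopropoxy-4-methoxy-3,6-diphenylphenyl acetate | CC(=O)Oc1c(I)c(-c2ccccc2)c(OC)c(OC(C)C)c1-c1ccccc1 | intermediate
13 | 1-(benzyloxy)-4-ethynylbenzene | C#Cc1ccc(OCc2ccccc2)cc1 | starting material
14 | 2-{[4-(benzyloxy)phenyl]ethynyl}-5-isopropoxy-4-methoxy-3,6-diphenylphenyl acetate | CC(=O)Oc1c(C#Cc2ccc(OCc3ccccc3)cc2)c(-c2ccccc2)c(OC)c(OC(C)C)c1-c1ccccc1 | intermediate
15 | 2-{2-[4-(benzyloxy)phenyl]-2-oxoacetyl}-5-isopropoxy-4-methoxy-3,6-diphenylphenyl acetate | CC(=O)Oc1c(C(=O)C(=O)c2ccc(OCc3ccccc3)cc2)c(-c2ccccc2)c(OC)c(OC(C)C)c1-c1ccccc1 | intermediate
16 | 1-[4-(benzyloxy)phenyl]-2-(2-hydroxy-4-isopropoxy-5-methoxy-3,6-diphenylphenyl)ethane-1,2-dione | COc1c(OC(C)C)c(-c2ccccc2)c(O)c(C(=O)C(=O)c2ccc(OCc3ccccc3)cc2)c1-c1ccccc1 | intermediate (not isolated)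
17 | 2-[4-(benzyloxy)phenyl]-2-hydroxy-6-isopropoxy-5-methoxy-4,7-diphenylbenzofuran-3(2H)-one (racemic) | COc1c(OC(C)C)c(-c2ccccc2)c2OC(O)(c3ccc(OCc4ccccc4)cc3)C(=O)c2c1-c1ccccc1 | intermediate (not isolated)
18 | 3-[4-(benzyloxy)phenyl]-3-hydroxy-6-isopropoxy-5-methoxy-4,7-diphenylbenzofuran-2(3H)-one (racemic) | COc1c(OC(C)C)c(-c2ccccc2)c2OC(=O)C(O)(c3ccc(OCc4ccccc4)cc3)c2c1-c1ccccc1 | intermediate
19 | 3,6-dihydroxy-3-(4-hydroxyphenyl)-5-methoxy-4,7-diphenylbenzofuran-2(3H)-one (racemic) | COc1c(O)c(-c2ccccc2)c2OC(=O)C(O)(c3ccc(O)cc3)c2c1-c1ccccc1 | intermediate (not isolated)
20 | 3-(4-hydroxyphenyl)-5-methoxy-4,7-diphenylbenzofuran-2,6-dione (CNP0282683.0) | COC1=C(c2ccccc2)C2=C(c3ccc(O)cc3)C(=O)OC2=C(c2ccccc2)C1=O | target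

## Step count and least certain steps

Total step count: 9. Longest linear sequence: 9 steps, from 1 to 20; compounds 4 and 13 enter as purchased fragments.

**Step 8 (key step).**
- **Risk:** the cascade may stall after hemiketal formation. The accepting C3 ketone is shielded by the C4 phenyl group and deactivated by donation from O1 and the para isopropoxy group, and the migrating ring is electron-rich, which slows an anionic shift. On prolonged exposure to methoxide, scission of the bond between the two carbonyl carbons could then take over.
- **Fallback:** it sets out from phenol 10 and returns at 18. A TiCl4-mediated ortho-hydroxyalkylation of 10 (Friedel–Crafts type, with the titanium phenoxide delivering the electrophile to the only free ring position) with ethyl 2-[4-(benzyloxy)phenyl]-2-oxoacetate F1 (prepared from diethyl oxalate and 4-(benzyloxy)phenylmagnesium bromide) should give ethyl 2-[4-(benzyloxy)phenyl]-2-hydroxy-2-(2-hydroxy-4-isopropoxy-5-methoxy-3,6-diphenylphenyl)acetate F2. F2 closes to 18 with loss of ethanol, spontaneously or with catalytic TsOH in toluene.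
- **Trade-off:** this forms C3–C3a and O1–C2 instead of O1–C2 and C3–aryl and is shorter. It gives up the intramolecular delivery of the main plan and asks for an intermolecular attack on a hindered aryl ketone.

**Step 7.**
- **Risk:** the neighbouring acetate carbonyl may take part in the oxypalladation by divalent palladium, leading to acyl transfer and ring closure onto the alkyne instead of dioxygenation. Thermal loss of the acetyl group at 140 °C followed by 5-endo cyclisation of the freed phenol is the related danger.
- **Fallback:** it sets out from 14 and returns at 15, replacing direct dioxygenation by hydration and alpha-oxidation. Hydration with catalytic Ph3PAuNTf2 in aqueous dioxane should give 2-{2-[4-(benzyloxy)phenyl]acetyl}-5-isopropoxy-4-methoxy-3,6-diphenylphenyl acetate F3, its regioisomer 2-{2-[4-(benzyloxy)phenyl]-2-oxoethyl}-5-isopropoxy-4-methoxy-3,6-diphenylphenyl acetate F4, or both. Riley oxidation (SeO2, wet dioxane, 100 °C) converts either ketone into the same diketone 15, so the regiochemistry of hydration does not matter, and any participation of the acetate in the hydration is productive.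

**Step 6.**
- **Risk:** oxidative addition of zerovalent palladium into an electron-rich iodide flanked by an acetoxy and a phenyl group may be slow. Copper-mediated homocoupling would then consume the alkyne, and slow loss of the acetyl group would allow cyclisation of the coupled product to a benzofuran.
- **Fallback:** it sets out from 10 and returns at 14, reversing the roles of the coupling partners so that the hindered ring carries the alkyne.
  - Ortho-formylation of 10 (MgCl2, Et3N, paraformaldehyde, MeCN, reflux) should give 2-hydroxy-4-isopropoxy-5-methoxy-3,6-diphenylbenzaldehyde F5.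
  - Ohira–Bestmann homologation (dimethyl (1-diazo-2-oxopropyl)phosphonate, K2CO3, MeOH) should give 2-ethynyl-5-isopropoxy-4-methoxy-3,6-diphenylphenol F6.
  - Acetylation as in step 5 should give 2-ethynyl-5-isopropoxy-4-methoxy-3,6-diphenylphenyl acetate F7.
  - Sonogashira coupling of F7 with 1-(benzyloxy)-4-iodobenzene, where oxidative addition occurs at an unhindered iodide, leads to 14.

**Step 9.**
- **Risk:** cleavage of the isopropyl ether needs warming towards 0 °C. At that stage boron bridging O5 and O6, or bound to the C6 carbonyl of the quinone methide already released, may remove the C5 methyl group. Capture of the C3 cation by chloride or by the arene scavenger and incomplete dehydration during the quench are lesser concerns; the last is met by brief treatment with TsOH in toluene.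
- **Fallback:** it sets out from 18 and returns at 20, separating dealkylation from chromophore formation.
  - Ionic hydrogenation (Et3SiH, TFA, CH2Cl2) removes the C3 hydroxyl and should give 3-[4-(benzyloxy)phenyl]-6-isopropoxy-5-methoxy-4,7-diphenylbenzofuran-2(3H)-one F8.
  - BCl3 with pentamethylbenzene then acts on a substrate that cannot ionise to a quinone methide and should give 6-hydroxy-3-(4-hydroxyphenyl)-5-methoxy-4,7-diphenylbenzofuran-2(3H)-one F9.
  - Dehydrogenation of F9 with DDQ gives 20.
- **Trade-off:** two extra steps and the return of an oxidant.

## Further compounds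

F1 | step 8 | ethyl 2-[4-(benzyloxy)phenyl]-2-oxoacetate | CCOC(=O)C(=O)c1ccc(OCc2ccccc2)cc1
F2 | step 8 | ethyl 2-[4-(benzyloxy)phenyl]-2-hydroxy-2-(2-hydroxy-4-isopropoxy-5-methoxy-3,6-diphenylphenyl)acetate (racemic) | CCOC(=O)C(O)(c1ccc(OCc2ccccc2)cc1)c1c(O)c(-c2ccccc2)c(OC(C)C)c(OC)c1-c1ccccc1
F3 | step 7 | 2-{2-[4-(benzyloxy)phenyl]acetyl}-5-isopropoxy-4-methoxy-3,6-diphenylphenyl acetate | CC(=O)Oc1c(C(=O)Cc2ccc(OCc3ccccc3)cc2)c(-c2ccccc2)c(OC)c(OC(C)C)c1-c1ccccc1
F4 | step 7 | 2-{2-[4-(benzyloxy)phenyl]-2-oxoethyl}-5-isopropoxy-4-methoxy-3,6-diphenylphenyl acetate | CC(=O)Oc1c(CC(=O)c2ccc(OCc3ccccc3)cc2)c(-c2ccccc2)c(OC)c(OC(C)C)c1-c1ccccc1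
F5 | step 6 | 2-hydroxy-4-isopropoxy-5-methoxy-3,6-diphenylbenzaldehyde | COc1c(OC(C)C)c(-c2ccccc2)c(O)c(C=O)c1-c1ccccc1
F6 | step 6 | 2-ethynyl-5-isopropoxy-4-methoxy-3,6-diphenylphenol | COc1c(OC(C)C)c(-c2ccccc2)c(O)c(C#C)c1-c1ccccc1
F7 | step 6 | 2-ethynyl-5-isopropoxy-4-methoxy-3,6-diphenylphenyl acetate | CC(=O)Oc1c(C#C)c(-c2ccccc2)c(OC)c(OC(C)C)c1-c1ccccc1
F8 | step 9 | 3-[4-(benzyloxy)phenyl]-6-isopropoxy-5-methoxy-4,7-diphenylbenzofuran-2(3H)-one (racemic) | COc1c(OC(C)C)c(-c2ccccc2)c2OC(=O)C(c3ccc(OCc4ccccc4)cc3)c2c1-c1ccccc1
F9 | step 9 | 6-hydroxy-3-(4-hydroxyphenyl)-5-methoxy-4,7-diphenylbenzofuran-2(3H)-one (racemic) | COc1c(O)c(-c2ccccc2)c2OC(=O)C(c3ccc(O)cc3)c2c1-c1ccccc1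
A1 | alternative 1 | 3-isopropoxy-4-methoxy-2-phenyl-4-(1-phenylvinyl)cyclobut-2-en-1-one (racemic; identical with 7) | CC(C)OC1=C(c2ccccc2)C(=O)C1(OC)C(=C)c1ccccc1
A2 | alternative 1 | 3-isopropoxy-4-methoxy-2,5-diphenylphenol (identical with 10) | COc1c(OC(C)C)c(-c2ccccc2)c(O)cc1-c1ccccc1
A3 | alternative 2 | 2-(3,4-dihydroxy-2,5-diphenylphenyl)-2-(4-hydroxyphenyl)acetic acid (racemic) | OC(=O)C(c1ccc(O)cc1)c1cc(-c2ccccc2)c(O)c(O)c1-c1ccccc1
A4 | alternative 2 | 2-(3,4-dioxo-2,5-diphenylcyclohexa-1,5-dien-1-yl)-2-(4-hydroxyphenyl)acetic acid (racemic) | OC(=O)C(c1ccc(O)cc1)C1=C(c2ccccc2)C(=O)C(=O)C(c2ccccc2)=C1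
A5 | alternative 2 | xylerythrin, 5-hydroxy-3-(4-hydroxyphenyl)-4,7-diphenylbenzofuran-2,6-dione | OC1=C(c2ccccc2)C2=C(c3ccc(O)cc3)C(=O)OC2=C(c2ccccc2)C1=O
A6 | alternative 3 | 2-[hydroxy(4-isopropoxyphenyl)methyl]-5-isopropoxy-4-methoxy-3,6-diphenylphenol (racemic) | COc1c(OC(C)C)c(-c2ccccc2)c(O)c(C(O)c2ccc(OC(C)C)cc2)c1-c1ccccc1
A7 | alternative 3 | 4-isopropoxybenzaldehyde | CC(C)Oc1ccc(C=O)cc1
A8 | alternative 3 | 6-isopropoxy-3-(4-isopropoxyphenyl)-5-methoxy-4,7-diphenylbenzofuran-2(3H)-one (racemic) | COc1c(OC(C)C)c(-c2ccccc2)c2OC(=O)C(c3ccc(OC(C)C)cc3)c2c1-c1ccccc1
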